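The constants used here were drawn at random within sensible limits; the result is computed.

You have a closed, stirred vessel holding starting material, a large excess of coupling partner and slightly less second reagent than starting material, and you run it at three temperatures.

all flasks: starting material 0.40 M; coupling partner 5.00 equiv; second reagent 0.950 equiv; time 80 min

|  | temperature |
|---|---|
| Friday's | 25 °C |
| Thursday's | 45 °C |
| Tuesday's | 5 °C |

    starting material + coupling partner → intermediate (k1 = 0.0016 M⁻¹ s⁻¹, Ea1 = 49.0 kJ mol⁻¹)
    second reagent + intermediate → target (k2 = 8.1 × 10⁻⁵ M⁻¹ s⁻¹, Ea2 = 57.0 kJ mol⁻¹)
    starting material + second reagent → side product (k3 = 0.0021 M⁻¹ s⁻¹, Ea3 = 65.0 kJ mol⁻¹)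
    target → over-reaction product (k4 = 3.4 × 10⁻⁷ s⁻¹, Ea4 = 106 kJ mol⁻¹)
    (constants at 25 °C)

- all constants are for 25 °C and move with temperature by the activation energies

- which flask leads in amount of target, in percent of the starting material charged ("all alike" within 1.5 percentage points) (Friday's / Thursday's / Tuesday's / all alike)
- how much target is there at the end, in percent of the starting material charged: Friday's
- how much target is there at the end, in percent of the starting material charged: Thursday's
- how much target is there at the end, in percent of the starting material charged: Tuesday's

Reckon each end of the run by hand, then join them. In Friday's flask at the front end, starting material leaves by two routes, and each route's speed is its rate constant times the partner's opening concentration: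

to intermediate: k × [coupling partner] = 0.192 min⁻¹
to side product: k × [second reagent] = 0.0479 min⁻¹
life of starting material = 1/(sum) = 4.17 min
share to intermediate = 80.0%

That life is far shorter than the run of 80 min, so the front end enters the count through its share and not through its time. Tuesday's life, 18.7 min, is also shorter than the run. At the back end, the over-reaction in Thursday's flask has a time of 3330 min, much longer than the run, so I drop it.

That leaves two times. One is the run. The other is the wait: the time the step to target would need to use up the intermediate at its opening rate, 1/(k × [second reagent]). In Friday's flask, [intermediate] = 0.320 M. The side route has taken its part of the second reagent, so [second reagent] = 0.300 M. These differ by 0.0200 M, so I treat them as equal, and the rate then thins as the pair thins: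

target = share × run/(run + wait)

Friday's wait is 686 min, far longer than the life of starting material, which makes this the rate-limiting step.

Thursday's: the step to target speeds up 4.24-fold, share 72.8%, wait 179 min
Tuesday's: the factor is 0.191, share 86.4%, wait 3300 min

So I expect 8.36% for Friday's, 22.5% for Thursday's and 2.05% for Tuesday's, with Thursday's ahead.

The forecast names Thursday's, with 8%, 22.5% and 1.5% for Friday's, Thursday's and Tuesday's, in its words “the slow second-order step 2 sets the yield”.

The simulation gives 8.05% for Friday's, 22.6% for Thursday's and 1.58% for Tuesday's, so Thursday's leads.

Part of Thursday's lead over Tuesday's comes from warming the step to target, which makes the wait 179 min against Tuesday's 3300 min: with temperature taken off that step, the lead falls from 21 percentage points to −0.12 points. Temperature on the side route works the other way and costs 14 points of that lead. Thursday's flask stands at 22.6% and not higher because of two things acting together: the reading at 80 min and not at 800 min, the largest single effect, where it holds 49.3%, and the side route, without which it holds 37.1%. Friday's wait serves again for the same flask left to 800 min: share × run/(run + wait) gives 43.1%, and the flask then holds 42.2%.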